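**Retrosynthetic overview**

1. Last C–C bond: the threo unit B is cut at C7–C8 by an Evans boron syn-aldol between an aryloxyacetyl imide on the second phenol of the core and an aldehyde that already carries the erythro unit C.
2. Both erythro units (A on the first core phenol, C on the aldehyde fragment) are cut at C7–C8 by a proposed MgCl2-catalysed anti-aldol of aryloxyacetyl imides with TIPS-vanillin. Each imide comes from O-alkylation of a phenol with a chloroacetyl oxazolidinone; each C9 alcohol comes from LiBH4 cleavage of the auxiliary.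
3. The two different arms are put on the C2-symmetric diphenol one after the other (mono-alkylation; arm A first, arm B second).
4. Rings: only the furofuran is built. Both tetrahydrofuran rings close in the first step (oxidative C8–C8' dimerisation of two molecules of sinapyl alcohol, then two intramolecular C7–O closures); the (+)-enantiomer is taken by chiral chromatography.
5. Protection is silyl only (TIPS on phenols, TBS on alcohols) and is removed in one fluoride step at the end.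

Assumption: both enantiomers of 4-benzyl-3-(chloroacetyl)oxazolidin-2-one are taken as catalogue compounds; C7 (benzylic), C8 (ether carbon) and C9 (CH2OH) follow lignan numbering, and the target is core (7S,8R,7'S,8'R), unit A erythro (7R,8S), unit B threo (7S,8S), unit C erythro (7S,8R).

**Route**

Step 1
Reactants: 1 sinapyl alcohol (two molecules couple to give one molecule of 2)
Product: 2 (+)-syringaresinol, the (7S,8R,7'S,8'R) furofuran
Conditions: FeCl3·6H2O (1.1 equiv per 1), acetone/H2O, rt; then preparative chiral SFC (amylose tris(3,5-dimethylphenylcarbamate) phase, CO2/MeOH), (+)-enantiomer collected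
Reagents that add atoms: sinapyl alcohol (the second molecule of 1), COc1cc(/C=C/CO)cc(OC)c1O
Why: Biomimetic oxidative β–β dimerisation of two molecules of 1: trivalent iron oxidises each phenol to a phenoxyl radical that can only couple at C8 (both ortho positions carry OMe), the two quinone methides of the C8–C8' dimer are trapped by the two 9-OH groups to close both tetrahydrofuran rings cis-fused with the aryl groups exo, so the syringaresinol diastereomer forms as a racemate and the absolute configuration is fixed by the chromatographic resolution.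

Step 2
Reactants: 3 vanillin
Product: 4 3-methoxy-4-[(triisopropylsilyl)oxy]benzaldehyde
Conditions: TIPSCl, imidazole, DMF, rt
Reagents that add atoms: triisopropylsilyl chloride, CC(C)[Si](Cl)(C(C)C)C(C)C
Why: Standard silylation of a phenol; the aryl TIPS ether survives carbonate, LiBH4, iBu2AlH and boron triflate and falls with fluoride at the end.

Step 3
Reactants: 5 4-hydroxy-3-methoxybenzonitrile; 6 (R)-4-benzyl-3-(chloroacetyl)oxazolidin-2-one
Product: 7 (R)-4-benzyl-3-[(4-cyano-2-methoxyphenoxy)acetyl]oxazolidin-2-one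
Conditions: K2CO3, DMF, 40 °C
Reagents that add atoms: none
Why: Williamson ether synthesis (SN2 at an α-chloro carbonyl carbon); the nitrile is a latent aldehyde that cannot interfere with enolisation or with LiBH4.

Step 4
Reactants: 7 (R)-4-benzyl-3-[(4-cyano-2-methoxyphenoxy)acetyl]oxazolidin-2-one; 4 3-methoxy-4-[(triisopropylsilyl)oxy]benzaldehyde
Product: 9 (R)-4-benzyl-3-[(2S,3S)-2-(4-cyano-2-methoxyphenoxy)-3-hydroxy-3-{3-methoxy-4-[(triisopropylsilyl)oxy]phenyl}propanoyl]oxazolidin-2-one, via trimethylsilyl ether 8 (not isolated)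
Conditions: MgCl2 (20 mol %), Et3N (2 equiv), TMSCl (1.5 equiv), EtOAc, 23 °C; then 1 M aq HCl/THF, 0 °C
Reagents that add atoms: none
Why: Proposed new method: a MgCl2-catalysed soft-enolisation anti-aldol of an N-(aryloxyacetyl)oxazolidinone — Et3N and MgCl2 deprotonate the acidified α-CH2 to the chelated (Z)-magnesium enolate (magnesium bridges the enolate oxygen and the ring carbonyl, the aryloxy oxygen can act as a third ligand), the magnesium-bound aldehyde is attacked through a boat-like closed transition state on the enolate face opposite the benzyl group with its aryl group turned away from the auxiliary, which sets (2S,3S) (anti, the erythro 7S,8R unit C after step 5), and TMSCl silylates the magnesium aldolate so that the catalyst turns over and retro-aldol and epimerisation are shut off; the closest known reaction is the magnesium-halide-catalysed anti-aldol of N-acyl oxazolidinones carrying α-alkyl groups with aromatic aldehydes, not shown for α-aryloxyacetyl imides.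

Step 5
Reactants: 9 anti-aldol adduct
Product: 10 4-{[(1S,2R)-1,3-dihydroxy-1-{3-methoxy-4-[(triisopropylsilyl)oxy]phenyl}propan-2-yl]oxy}-3-methoxybenzonitrile (erythro)
Conditions: LiBH4, THF, H2O (1 equiv), 0 °C
Reagents that add atoms: none
Why: Reductive cleavage of the N-acyl oxazolidinone (hydride attacks the exocyclic carbonyl) gives the C9 alcohol; nitrile, silyl ether and both stereocentres are untouched.

Step 6
Reactants: 10 erythro diol
Product: 11 4-{[(1S,2R)-1,3-bis[(tert-butyldimethylsilyl)oxy]-1-{3-methoxy-4-[(triisopropylsilyl)oxy]phenyl}propan-2-yl]oxy}-3-methoxybenzonitrile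
Conditions: TBSOTf (2.5 equiv), 2,6-lutidine (4 equiv), CH2Cl2, −78 → 0 °C
Reagents that add atoms: tert-butyldimethylsilyl triflate, CC(C)(C)[Si](C)(C)OS(=O)(=O)C(F)(F)F
Why: Silyl triflate with a hindered pyridine base silylates the primary and the secondary benzylic alcohol without acid, so the diol cannot consume boron triflate later.

Step 7
Reactants: 11 bis-TBS nitrile
Product: 13 4-{[(1S,2R)-1,3-bis[(tert-butyldimethylsilyl)oxy]-1-{3-methoxy-4-[(triisopropylsilyl)oxy]phenyl}propan-2-yl]oxy}-3-methoxybenzaldehyde, via N-aluminio aldimine 12 (not isolated)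
Conditions: iBu2AlH (1.3 equiv), toluene, −78 °C; then aq. KNaC4H4O6 (potassium sodium tartrate), rt
Reagents that add atoms: water, O
Why: Partial reduction of an aryl nitrile stops at the N-metalated aldimine, which is hydrolysed on work-up to the aldehyde; silyl ethers and stereocentres are inert.

Step 8
Reactants: 2 (+)-syringaresinol (2 equiv, excess recovered); 14 (S)-4-benzyl-3-(chloroacetyl)oxazolidin-2-one
Product: 15 (S)-4-benzyl-3-({4-[(1S,3aR,4S,6aR)-4-(4-hydroxy-3,5-dimethoxyphenyl)tetrahydro-1H,3H-furo[3,4-c]furan-1-yl]-2,6-dimethoxyphenoxy}acetyl)oxazolidin-2-one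
Conditions: K2CO3 (1.0 equiv), DMF, 40 °C
Reagents that add atoms: none
Why: Williamson ether synthesis; the two phenols of C2-symmetric 2 are homotopic, so mono-alkylation gives one compound and the excess of 2 holds back the bis-ether.

Step 9
Reactants: 15 mono-(aryloxyacetyl imide) of syringaresinol; 4 3-methoxy-4-[(triisopropylsilyl)oxy]benzaldehyde
Product: 17 (S)-4-benzyl-3-[(2R,3R)-3-hydroxy-3-{3-methoxy-4-[(triisopropylsilyl)oxy]phenyl}-2-(syringaresinol-4-yloxy)propanoyl]oxazolidin-2-one, via bis(trimethylsilyl) ether 16 (not isolated)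
Conditions: MgCl2 (20 mol %), Et3N (4 equiv), TMSCl (3 equiv), EtOAc, 23 °C; then 1 M aq HCl/THF, 0 °C
Reagents that add atoms: none
Why: Proposed new method: the same MgCl2-catalysed soft-enolisation anti-aldol as in step 4, now with the (S)-auxiliary — the chelated (Z)-magnesium enolate is attacked by the magnesium-bound aldehyde on the face opposite the benzyl group through a boat-like closed transition state to give (2R,3R) (anti, the erythro 7R,8S unit A after step 10), the free core phenol is silylated in the flask and freed again on acidic work-up, and TMSCl trapping of the aldolate gives turnover and irreversibility; the closest known reaction is the magnesium-halide-catalysed anti-aldol of α-alkyl N-acyl oxazolidinones with aromatic aldehydes.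

Step 10
Reactants: 17 anti-aldol adduct
Product: 18 (+)-syringaresinol mono-ether whose one phenolic oxygen carries C2 of (1R,2S)-1-{3-methoxy-4-[(triisopropylsilyl)oxy]phenyl}propane-1,3-diol (erythro unit A; second core phenol free)
Conditions: LiBH4, THF, H2O (1 equiv), 0 °C
Reagents that add atoms: none
Why: Reductive cleavage of the N-acyl oxazolidinone to the primary alcohol; no stereocentre is touched.

Step 11
Reactants: 18 unit-A diol with free core phenol; 6 (R)-4-benzyl-3-(chloroacetyl)oxazolidin-2-one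
Product: 19 compound 18 whose second core phenol carries CH2C(=O) bound to N of (R)-4-benzyloxazolidin-2-one
Conditions: K2CO3, DMF, 40 °C
Reagents that add atoms: none
Why: Williamson ether synthesis; carbonate deprotonates only the phenol, so the aliphatic diol of unit A does not react.

Step 12
Reactants: 19 aryloxyacetyl imide with free unit-A diol
Product: 20 compound 19 with the C7 and C9 hydroxyls of unit A as TBS ethers
Conditions: TBSOTf (2.5 equiv), 2,6-lutidine (4 equiv), CH2Cl2, −78 → −20 °C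
Reagents that add atoms: tert-butyldimethylsilyl triflate, CC(C)(C)[Si](C)(C)OS(=O)(=O)C(F)(F)F
Why: Low-temperature silylation with silyl triflate and a hindered base is the usual way to protect alcohols next to an N-acyl oxazolidinone, which it leaves intact.

Step 13
Reactants: 20 bis-TBS aryloxyacetyl imide; 13 aldehyde carrying unit C
Product: 22 syn-aldol adduct with (2R,3S) configuration in the new propanoyl unit B on the (R)-auxiliary, via dibutylboron (Z)-enolate 21 (not isolated)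
Conditions: nBu2BOTf (1.3 equiv), iPr2NEt (1.5 equiv), CH2Cl2, −78 → 0 °C; then 13 (1.2 equiv), −78 → 0 °C; then aq. KH2PO4/K2HPO4 buffer (pH 7), MeOH, 30 % H2O2, 0 °C
Reagents that add atoms: none
Why: Evans boron syn-aldol: the (Z)-boron enolate (geometry fixed by A(1,3) strain) reacts through a chair Zimmerman–Traxler transition state with the ring carbonyl turned away from boron, so the (R)-benzyl group sends the aldehyde to the opposite enolate face and gives the (2R,3S) syn adduct, the threo 7S,8S unit B after step 14.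

Step 14
Reactants: 22 syn-aldol adduct
Product: 23 the target with both guaiacyl phenols as TIPS ethers and the C7 and C9 hydroxyls of units A and C as TBS ethers (unit B diol free)
Conditions: LiBH4, THF, H2O (1 equiv), 0 °C
Reagents that add atoms: none
Why: Reductive cleavage of the last N-acyl oxazolidinone to the C9 alcohol of unit B; silyl ethers and all stereocentres are untouched.

Step 15
Reactants: 23 hexasilyl ether
Product: 24 target, CNP0316493.3
Conditions: Bu4NF/AcOH (1:1, 10 equiv), THF, 0 °C → rt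
Reagents that add atoms: none
Why: Fluoride cleaves all four TBS and both TIPS ethers, and the acetic acid buffer keeps the phenoxides protonated so that the p-hydroxybenzyl alcohols do not form quinone methides and no stereocentre is put at risk.

**Compound list**

1 | sinapyl alcohol, (E)-4-(3-hydroxyprop-1-enyl)-2,6-dimethoxyphenol | COc1cc(/C=C/CO)cc(OC)c1O | starting material
2 | (+)-syringaresinol, 4,4'-[(1S,3aR,4S,6aR)-tetrahydro-1H,3H-furo[3,4-c]furan-1,4-diyl]bis(2,6-dimethoxyphenol) | COc1cc([C@H]2OC[C@H]3[C@@H]2CO[C@@H]3c2cc(OC)c(O)c(OC)c2)cc(OC)c1O | intermediate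
3 | vanillin, 4-hydroxy-3-methoxybenzaldehyde | COc1cc(C=O)ccc1O | starting material
4 | 3-methoxy-4-[(triisopropylsilyl)oxy]benzaldehyde | COc1cc(C=O)ccc1O[Si](C(C)C)(C(C)C)C(C)C | intermediate
5 | 4-hydroxy-3-methoxybenzonitrile | COc1cc(C#N)ccc1O | starting material
6 | (R)-4-benzyl-3-(chloroacetyl)oxazolidin-2-one | ClCC(=O)N1[C@H](Cc2ccccc2)COC1=O | starting material
7 | (R)-4-benzyl-3-[(4-cyano-2-methoxyphenoxy)acetyl]oxazolidin-2-one | COc1cc(C#N)ccc1OCC(=O)N1[C@H](Cc2ccccc2)COC1=O | intermediate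
8 | O-trimethylsilyl ether of 9, (2S,3S) | N#Cc1ccc(O[C@H](C(=O)N2[C@H](Cc3ccccc3)COC2=O)[C@@H](O[Si](C)(C)C)c4ccc(O[Si](C(C)C)(C(C)C)C(C)C)c(OC)c4)c(OC)c1 | intermediate (not isolated)
9 | (R)-4-benzyl-3-[(2S,3S)-2-(4-cyano-2-methoxyphenoxy)-3-hydroxy-3-{3-methoxy-4-[(triisopropylsilyl)oxy]phenyl}propanoyl]oxazolidin-2-one | N#Cc1ccc(O[C@H](C(=O)N2[C@H](Cc3ccccc3)COC2=O)[C@@H](O)c4ccc(O[Si](C(C)C)(C(C)C)C(C)C)c(OC)c4)c(OC)c1 | intermediate
10 | 4-{[(1S,2R)-1,3-dihydroxy-1-{3-methoxy-4-[(triisopropylsilyl)oxy]phenyl}propan-2-yl]oxy}-3-methoxybenzonitrile | N#Cc1ccc(O[C@H](CO)[C@@H](O)c2ccc(O[Si](C(C)C)(C(C)C)C(C)C)c(OC)c2)c(OC)c1 | intermediate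
11 | 4-{[(1S,2R)-1,3-bis[(tert-butyldimethylsilyl)oxy]-1-{3-methoxy-4-[(triisopropylsilyl)oxy]phenyl}propan-2-yl]oxy}-3-methoxybenzonitrile | N#Cc1ccc(O[C@H](CO[Si](C)(C)C(C)(C)C)[C@@H](O[Si](C)(C)C(C)(C)C)c2ccc(O[Si](C(C)C)(C(C)C)C(C)C)c(OC)c2)c(OC)c1 | intermediate
12 | N-(diisobutylaluminio)imine of aldehyde 13 | CC(C)C[Al](CC(C)C)N=Cc1ccc(O[C@H](CO[Si](C)(C)C(C)(C)C)[C@@H](O[Si](C)(C)C(C)(C)C)c2ccc(O[Si](C(C)C)(C(C)C)C(C)C)c(OC)c2)c(OC)c1 | intermediate (not isolated)
13 | 4-{[(1S,2R)-1,3-bis[(tert-butyldimethylsilyl)oxy]-1-{3-methoxy-4-[(triisopropylsilyl)oxy]phenyl}propan-2-yl]oxy}-3-methoxybenzaldehyde | O=Cc1ccc(O[C@H](CO[Si](C)(C)C(C)(C)C)[C@@H](O[Si](C)(C)C(C)(C)C)c2ccc(O[Si](C(C)C)(C(C)C)C(C)C)c(OC)c2)c(OC)c1 | intermediate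
14 | (S)-4-benzyl-3-(chloroacetyl)oxazolidin-2-one | ClCC(=O)N1[C@@H](Cc2ccccc2)COC1=O | starting material
15 | (+)-syringaresinol mono-ether: one phenolic O carries CH2C(=O) bound to N of (S)-4-benzyloxazolidin-2-one | O=C(COc1c(OC)cc([C@H]2OC[C@H]3[C@@H]2CO[C@@H]3c2cc(OC)c(O)c(OC)c2)cc1OC)N1[C@@H](Cc2ccccc2)COC1=O | intermediate
16 | bis(trimethylsilyl) derivative of 17 (aldol oxygen and free core phenol silylated) | COc1cc([C@@H](O[Si](C)(C)C)[C@H](C(=O)N2[C@@H](Cc3ccccc3)COC2=O)Oc2c(OC)cc([C@H]3OC[C@H]4[C@@H]3CO[C@@H]4c3cc(OC)c(O[Si](C)(C)C)c(OC)c3)cc2OC)ccc1O[Si](C(C)C)(C(C)C)C(C)C | intermediate (not isolated)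
17 | (S)-4-benzyl-3-[(2R,3R)-3-hydroxy-3-{3-methoxy-4-[(triisopropylsilyl)oxy]phenyl}-2-(syringaresinol-4-yloxy)propanoyl]oxazolidin-2-one | COc1cc([C@@H](O)[C@H](C(=O)N2[C@@H](Cc3ccccc3)COC2=O)Oc2c(OC)cc([C@H]3OC[C@H]4[C@@H]3CO[C@@H]4c3cc(OC)c(O)c(OC)c3)cc2OC)ccc1O[Si](C(C)C)(C(C)C)C(C)C | intermediate
18 | (+)-syringaresinol mono-ether with C2 of (1R,2S)-1-{3-methoxy-4-[(triisopropylsilyl)oxy]phenyl}propane-1,3-diol (erythro unit A, 7R,8S) | COc1cc([C@@H](O)[C@H](CO)Oc2c(OC)cc([C@H]3OC[C@H]4[C@@H]3CO[C@@H]4c3cc(OC)c(O)c(OC)c3)cc2OC)ccc1O[Si](C(C)C)(C(C)C)C(C)C | intermediate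
19 | 18 with the second core phenol as OCH2C(=O)–N ether-imide of (R)-4-benzyloxazolidin-2-one | COc1cc([C@@H](O)[C@H](CO)Oc2c(OC)cc([C@H]3OC[C@H]4[C@@H]3CO[C@@H]4c3cc(OC)c(OCC(=O)N5[C@H](Cc6ccccc6)COC5=O)c(OC)c3)cc2OC)ccc1O[Si](C(C)C)(C(C)C)C(C)C | intermediate
20 | 19 with the C7 and C9 hydroxyls of unit A as TBS ethers | COc1cc([C@@H](O[Si](C)(C)C(C)(C)C)[C@H](CO[Si](C)(C)C(C)(C)C)Oc2c(OC)cc([C@H]3OC[C@H]4[C@@H]3CO[C@@H]4c3cc(OC)c(OCC(=O)N5[C@H](Cc6ccccc6)COC5=O)c(OC)c3)cc2OC)ccc1O[Si](C(C)C)(C(C)C)C(C)C | intermediate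
21 | dibutylboron (Z)-enolate of 20 | COc1cc([C@@H](O[Si](C)(C)C(C)(C)C)[C@H](CO[Si](C)(C)C(C)(C)C)Oc2c(OC)cc([C@H]3OC[C@H]4[C@@H]3CO[C@@H]4c3cc(OC)c(O/C=C(\OB(CCCC)CCCC)N5[C@H](Cc6ccccc6)COC5=O)c(OC)c3)cc2OC)ccc1O[Si](C(C)C)(C(C)C)C(C)C | intermediate (not isolated)
22 | syn-aldol adduct: (2R,3S)-3-hydroxy-2-(core aryloxy)-3-aryl-propanoyl imide of (R)-4-benzyloxazolidin-2-one, aryl = 3-methoxy-4-(unit C oxy)phenyl, units A and C silylated | COc1cc([C@@H](O[Si](C)(C)C(C)(C)C)[C@H](CO[Si](C)(C)C(C)(C)C)Oc2c(OC)cc([C@H]3OC[C@H]4[C@@H]3CO[C@@H]4c3cc(OC)c(O[C@@H](C(=O)N4[C@H](Cc5ccccc5)COC4=O)[C@@H](O)c4ccc(O[C@H](CO[Si](C)(C)C(C)(C)C)[C@@H](O[Si](C)(C)C(C)(C)C)c5ccc(O[Si](C(C)C)(C(C)C)C(C)C)c(OC)c5)c(OC)c4)c(OC)c3)cc2OC)ccc1O[Si](C(C)C)(C(C)C)C(C)C | intermediate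
23 | target with both guaiacyl phenols as TIPS ethers and C7-OH and C9-OH of units A and C as TBS ethers | COc1cc([C@@H](O[Si](C)(C)C(C)(C)C)[C@H](CO[Si](C)(C)C(C)(C)C)Oc2c(OC)cc([C@H]3OC[C@H]4[C@@H]3CO[C@@H]4c3cc(OC)c(O[C@@H](CO)[C@@H](O)c4ccc(O[C@H](CO[Si](C)(C)C(C)(C)C)[C@@H](O[Si](C)(C)C(C)(C)C)c5ccc(O[Si](C(C)C)(C(C)C)C(C)C)c(OC)c5)c(OC)c4)c(OC)c3)cc2OC)ccc1O[Si](C(C)C)(C(C)C)C(C)C | intermediate
24 | CNP0316493.3: (+)-syringaresinol bearing erythro-(7R,8S)-guaiacylglycerol-8-yl on one phenol and, on the other, threo-(7S,8S)-guaiacylglycerol-8-yl whose phenol carries erythro-(7S,8R)-guaiacylglycerol-8-yl | COc1cc([C@@H](O)[C@H](CO)Oc2c(OC)cc([C@H]3OC[C@H]4[C@@H]3CO[C@@H]4c3cc(OC)c(O[C@@H](CO)[C@@H](O)c4ccc(O[C@H](CO)[C@@H](O)c5ccc(O)c(OC)c5)c(OC)c4)c(OC)c3)cc2OC)ccc1O | target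

**Count**

Total steps: 15. Longest linear sequence: 9 steps (steps 1, 8, 9, 10, 11, 12, 13, 14, 15, from 1 to 24); the aldehyde branch (steps 3–7) joins at step 13.

**Three steps most likely to fail, with fallbacks**

Step 4 (proposed new method; anti selectivity and turnover with an α-aryloxy enolate are unproven). The fallback uses known reactions, sets out from 5 and 14 and comes back at 10; it reaches the erythro unit by a syn-aldol followed by inversion at C7. Phenol 5 is alkylated with the (S)-imide 14 (K2CO3, DMF) to (S)-4-benzyl-3-[(4-cyano-2-methoxyphenoxy)acetyl]oxazolidin-2-one F1. Its dibutylboron enolate (nBu2BOTf, iPr2NEt, CH2Cl2, −78 °C, then H2O2 work-up) adds to 4 in the Evans syn mode to give the (2S,3R) syn adduct F2. LiBH4 gives the threo (1R,2R) diol F3. The secondary benzylic alcohol alone is oxidised (4-acetamido-TEMPO 5 mol %, HNO3 and HCl 10 mol % each, O2, MeCN/H2O, 45 °C) to the (R)-configured aryl ketone F4. Chelation-controlled reduction with Zn(BH4)2 (Et2O/THF, −30 °C) gives the erythro diol 10; the minor threo isomer is removed on silica.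

Step 9 (the same new method on the real substrate; many Lewis-basic methoxy groups and a free phenol could stop catalyst turnover or erode selectivity). The fallback uses known reactions, sets out from 2 and 6 and comes back at 18. Diphenol 2 (excess) is mono-alkylated with the (R)-imide 6 (K2CO3, DMF) to the (R)-auxiliary aryloxyacetyl imide of syringaresinol F5. Its dibutylboron enolate (nBu2BOTf and iPr2NEt in excess to cover the phenol, CH2Cl2, −78 °C) adds to 4 in the Evans syn mode to give the (2R,3S) syn adduct F6. LiBH4 gives the threo (7S,8S) diol F7, the C7 epimer of 18. Aerobic nitroxyl oxidation (same conditions as above, which spare the primary alcohol and the free phenol) gives the (8S)-configured aryl ketone F8. Zn(BH4)2 reduction under chelation control gives the erythro (7R,8S) alcohol, which is 18.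

Step 13 (late union of two precious fragments; the hindered, electron-rich aldehyde 13 may add slowly to a boron enolate that is surrounded by silyl ethers and methoxy groups). The fallback changes the convergent union into a linear build-up of arm B, sets out from 20 and comes back at 24. The boron enolate of 20 is added to the small, cheap aldehyde 4-formyl-2-methoxyphenyl acetate F9 to give the syn adduct with an aryl acetate F10. LiBH4 cleaves both the auxiliary and the acetate to give the unit-B diol with a free guaiacyl phenol F11. This phenol alone is alkylated with 6 (K2CO3, DMF) to the aryloxyacetyl imide F12. The MgCl2-catalysed anti-aldol of step 4 with aldehyde 4 (the free diol is silylated in the flask and freed on work-up) gives the unit-C adduct F13. LiBH4 gives the unit-C diol F14, and the fluoride conditions of step 15 turn F14 directly into 24.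

**Further compounds**

F1 | step 4 | (S)-4-benzyl-3-[(4-cyano-2-methoxyphenoxy)acetyl]oxazolidin-2-one | COc1cc(C#N)ccc1OCC(=O)N1[C@@H](Cc2ccccc2)COC1=O
F2 | step 4 | (S)-4-benzyl-3-[(2S,3R)-2-(4-cyano-2-methoxyphenoxy)-3-hydroxy-3-{3-methoxy-4-[(triisopropylsilyl)oxy]phenyl}propanoyl]oxazolidin-2-one | N#Cc1ccc(O[C@H](C(=O)N2[C@@H](Cc3ccccc3)COC2=O)[C@H](O)c4ccc(O[Si](C(C)C)(C(C)C)C(C)C)c(OC)c4)c(OC)c1
F3 | step 4 | 4-{[(1R,2R)-1,3-dihydroxy-1-{3-methoxy-4-[(triisopropylsilyl)oxy]phenyl}propan-2-yl]oxy}-3-methoxybenzonitrile (threo) | N#Cc1ccc(O[C@H](CO)[C@H](O)c2ccc(O[Si](C(C)C)(C(C)C)C(C)C)c(OC)c2)c(OC)c1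
F4 | step 4 | 4-{[(2R)-3-hydroxy-1-{3-methoxy-4-[(triisopropylsilyl)oxy]phenyl}-1-oxopropan-2-yl]oxy}-3-methoxybenzonitrile | N#Cc1ccc(O[C@H](CO)C(=O)c2ccc(O[Si](C(C)C)(C(C)C)C(C)C)c(OC)c2)c(OC)c1
F5 | step 9 | (+)-syringaresinol mono-ether: one phenolic O carries CH2C(=O) bound to N of (R)-4-benzyloxazolidin-2-one | O=C(COc1c(OC)cc([C@H]2OC[C@H]3[C@@H]2CO[C@@H]3c2cc(OC)c(O)c(OC)c2)cc1OC)N1[C@H](Cc2ccccc2)COC1=O
F6 | step 9 | (R)-4-benzyl-3-[(2R,3S)-3-hydroxy-3-{3-methoxy-4-[(triisopropylsilyl)oxy]phenyl}-2-(syringaresinol-4-yloxy)propanoyl]oxazolidin-2-one | COc1cc([C@H](O)[C@H](C(=O)N2[C@H](Cc3ccccc3)COC2=O)Oc2c(OC)cc([C@H]3OC[C@H]4[C@@H]3CO[C@@H]4c3cc(OC)c(O)c(OC)c3)cc2OC)ccc1O[Si](C(C)C)(C(C)C)C(C)C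
F7 | step 9 | (+)-syringaresinol mono-ether with C2 of (1S,2S)-1-{3-methoxy-4-[(triisopropylsilyl)oxy]phenyl}propane-1,3-diol (threo, C7 epimer of 18) | COc1cc([C@H](O)[C@H](CO)Oc2c(OC)cc([C@H]3OC[C@H]4[C@@H]3CO[C@@H]4c3cc(OC)c(O)c(OC)c3)cc2OC)ccc1O[Si](C(C)C)(C(C)C)C(C)C
F8 | step 9 | (+)-syringaresinol mono-ether with C2 of (2S)-3-hydroxy-1-{3-methoxy-4-[(triisopropylsilyl)oxy]phenyl}propan-1-one | COc1cc(C(=O)[C@H](CO)Oc2c(OC)cc([C@H]3OC[C@H]4[C@@H]3CO[C@@H]4c3cc(OC)c(O)c(OC)c3)cc2OC)ccc1O[Si](C(C)C)(C(C)C)C(C)C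
F9 | step 13 | 4-formyl-2-methoxyphenyl acetate | CC(=O)Oc1ccc(C=O)cc1OC
F10 | step 13 | syn-aldol adduct of 20 with F9: (2R,3S)-3-(4-acetoxy-3-methoxyphenyl)-3-hydroxy-2-(core aryloxy)propanoyl imide of (R)-4-benzyloxazolidin-2-one, unit A silylated | COc1cc([C@@H](O[Si](C)(C)C(C)(C)C)[C@H](CO[Si](C)(C)C(C)(C)C)Oc2c(OC)cc([C@H]3OC[C@H]4[C@@H]3CO[C@@H]4c3cc(OC)c(O[C@@H](C(=O)N4[C@H](Cc5ccccc5)COC4=O)[C@@H](O)c4ccc(OC(C)=O)c(OC)c4)c(OC)c3)cc2OC)ccc1O[Si](C(C)C)(C(C)C)C(C)C
F11 | step 13 | silylated unit A on the core plus threo (7S,8S) unit B with free diol and free guaiacyl phenol | COc1cc([C@@H](O[Si](C)(C)C(C)(C)C)[C@H](CO[Si](C)(C)C(C)(C)C)Oc2c(OC)cc([C@H]3OC[C@H]4[C@@H]3CO[C@@H]4c3cc(OC)c(O[C@@H](CO)[C@@H](O)c4ccc(O)c(OC)c4)c(OC)c3)cc2OC)ccc1O[Si](C(C)C)(C(C)C)C(C)C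
F12 | step 13 | F11 with the unit-B phenol as OCH2C(=O)–N ether-imide of (R)-4-benzyloxazolidin-2-one | COc1cc([C@@H](O[Si](C)(C)C(C)(C)C)[C@H](CO[Si](C)(C)C(C)(C)C)Oc2c(OC)cc([C@H]3OC[C@H]4[C@@H]3CO[C@@H]4c3cc(OC)c(O[C@@H](CO)[C@@H](O)c4ccc(OCC(=O)N5[C@H](Cc6ccccc6)COC5=O)c(OC)c4)c(OC)c3)cc2OC)ccc1O[Si](C(C)C)(C(C)C)C(C)C
F13 | step 13 | anti-aldol adduct of F12 with 4: (2S,3S)-3-hydroxy-3-{3-methoxy-4-[(triisopropylsilyl)oxy]phenyl}-2-(unit-B aryloxy)propanoyl imide of (R)-4-benzyloxazolidin-2-one | COc1cc([C@@H](O[Si](C)(C)C(C)(C)C)[C@H](CO[Si](C)(C)C(C)(C)C)Oc2c(OC)cc([C@H]3OC[C@H]4[C@@H]3CO[C@@H]4c3cc(OC)c(O[C@@H](CO)[C@@H](O)c4ccc(O[C@H](C(=O)N5[C@H](Cc6ccccc6)COC5=O)[C@@H](O)c5ccc(O[Si](C(C)C)(C(C)C)C(C)C)c(OC)c5)c(OC)c4)c(OC)c3)cc2OC)ccc1O[Si](C(C)C)(C(C)C)C(C)C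
F14 | step 13 | target with both guaiacyl phenols as TIPS ethers and only C7-OH and C9-OH of unit A as TBS ethers | COc1cc([C@@H](O[Si](C)(C)C(C)(C)C)[C@H](CO[Si](C)(C)C(C)(C)C)Oc2c(OC)cc([C@H]3OC[C@H]4[C@@H]3CO[C@@H]4c3cc(OC)c(O[C@@H](CO)[C@@H](O)c4ccc(O[C@H](CO)[C@@H](O)c5ccc(O[Si](C(C)C)(C(C)C)C(C)C)c(OC)c5)c(OC)c4)c(OC)c3)cc2OC)ccc1O[Si](C(C)C)(C(C)C)C(C)C
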